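**Retrosynthetic overview**
- The vanillate C–O bond and the C6 carbinol come last, from an Evans–Tishchenko reduction of a ten-membered β-hydroxy enone with silyl-protected vanillin (made from catechol); this puts the ester on C8–O and sets C6 1,3-anti in one step.
- The ten-membered carbocycle is the only ring formed. It is closed at C9–C10 before the ester goes on, by a nickel-catalysed reductive alkyl–alkenyl coupling in which a C9 radical is captured by a Z-alkenylnickel (key step).
- The open chain comes from alkynyl addition to an aldol aldehyde (C5–C6), propargylic oxidation, and syn-methylcupration of the ynone (Z-C4=C5).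
- C7 and C8 come from an organocatalytic anti cross-aldol of 3-methylbutanal with chloroacetaldehyde; the Z-alkenyl iodide comes from an iodo-Wittig reaction on pent-4-ynal.

Assumption and atom labels: the SMILES is read literally, i.e. both ring alkenes Z (ring bonds cis) and C8 R, C7 S, C6 R, where C8 = ester carbon, C7 = isopropyl carbon, C6 = carbinol carbon, then C5=C4(Me), C3, C2, C1=C10(Me), C9.

**Route**

Step 1
Reactants: 1 benzene-1,2-diol (catechol)
Product: 2 2-methoxyphenol (guaiacol)
Conditions: MeI (1.0 equiv), K2CO3 (1.0 equiv), acetone, reflux; unreacted 1 recovered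
Reagents that add atoms: iodomethane, IC
Why: Williamson ether synthesis; with one equivalent of MeI the hydrogen-bonded monophenoxide is alkylated once, and the less acidic product reacts more slowly.

Step 2
Reactants: 2 2-methoxyphenol (guaiacol); 3 oxoacetic acid (glyoxylic acid)
Product: 6 4-hydroxy-3-methoxybenzaldehyde (vanillin), via aryl mandelic acid 4 (not isolated), via aryl keto acid 5 (not isolated)
Conditions: NaOH, H2O, 30 °C; then CuSO4 (cat.), O2 (air), 95 °C; then H2SO4, 60 °C
Reagents that add atoms: none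
Why: Electrophilic aromatic hydroxyalkylation para to the phenoxide oxygen, then copper-catalysed aerobic oxidation to the aryl glyoxylate and acid-induced decarboxylation (the guaiacol–glyoxylic acid vanillin process).

Step 3
Reactants: 6 4-hydroxy-3-methoxybenzaldehyde (vanillin)
Product: 7 4-[(tert-butyldimethylsilyl)oxy]-3-methoxybenzaldehyde
Conditions: TBSCl, imidazole, DMF, 23 °C
Reagents that add atoms: tert-butyldimethylsilyl chloride, CC(C)(C)[Si](C)(C)Cl
Why: Silyl ether formation; the free phenol would otherwise bind the samarium catalyst of step 10.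

Step 4
Reactants: 8 pent-4-ynal
Product: 9 (5Z)-6-iodohept-5-en-1-yne
Conditions: [EtPPh3]I, n-BuLi, THF, 23 °C; [I][I], −78 °C; NaN(SiMe3)2, −20 °C; then 8, −78 → 23 °C
Reagents that add atoms: ethyltriphenylphosphonium iodide, CC[P+](c1ccccc1)(c1ccccc1)c1ccccc1.[I-]; iodine, [I][I]
Why: Stork–Zhao-type α-iodoethylidene Wittig olefination; the unstabilised iodo-ylide reacts through the kinetic cis-oxaphosphetane and gives the Z-2-iodoalkene (iodine cis to the chain).

Step 5
Reactants: 10 3-methylbutanal; 11 chloroacetaldehyde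
Product: 12 (2R,3S)-4-chloro-3-hydroxy-2-(propan-2-yl)butanal
Conditions: (R)-bis[3,5-bis(trifluoromethyl)phenyl](pyrrolidin-2-yl)methanol (10 mol%), 11 (40% in H2O, 1.5 equiv), THF, 23 °C; crude product used at once
Reagents that add atoms: none
Why: Diarylprolinol-catalysed direct cross-aldol (enamine catalysis); the E-enamine of 10 adds to the hydrogen-bonded, highly electrophilic aldehyde through the List–Houk-type transition state, giving the anti aldol and fixing C7 and C8 (the D-proline-series catalyst is chosen by this model; the other enantiomer would give ent-12).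

Step 6
Reactants: 9 (5Z)-6-iodohept-5-en-1-yne; 12 (2R,3S)-4-chloro-3-hydroxy-2-(propan-2-yl)butanal
Product: 14 (2S,3S,4RS,9Z)-1-chloro-10-iodo-3-(propan-2-yl)undec-9-en-5-yne-2,4-diol, via alkynylmagnesium bromide 13 (not isolated)
Conditions: 9 (2.4 equiv), EtMgBr (2.3 equiv), THF, 40 °C; then 12, −78 → −20 °C; 1 M HCl, 0 °C
Reagents that add atoms: none
Why: Grignard 1,2-addition of the alkynylmagnesium bromide to the aldehyde (the first equivalent only deprotonates the hydroxyl and returns 9); C7 and C8 are untouched at low temperature, and the C6 epimer mixture is erased by the oxidation in step 7.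

Step 7
Reactants: 14 (2S,3S,4RS,9Z)-1-chloro-10-iodo-3-(propan-2-yl)undec-9-en-5-yne-2,4-diol
Product: 15 (2S,3R,9Z)-1-chloro-2-hydroxy-10-iodo-3-(propan-2-yl)undec-9-en-5-yn-4-one
Conditions: MnO2 (20 equiv), CH2Cl2, 23 °C
Reagents that add atoms: none
Why: Chemoselective MnO2 oxidation of the propargylic alcohol; the unactivated C8 hydroxyl, the chlorohydrin and the alkenyl iodide do not react, and the neutral conditions leave the α-stereocentre C7 intact.

Step 8
Reactants: 15 (2S,3R,9Z)-1-chloro-2-hydroxy-10-iodo-3-(propan-2-yl)undec-9-en-5-yn-4-one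
Product: 16 (2S,3R,5Z,9Z)-1-chloro-2-hydroxy-10-iodo-6-methyl-3-(propan-2-yl)undeca-5,9-dien-4-one
Conditions: Me2CuLi (from MeLi and CuI, 3 equiv), Et2O, −78 °C, 20 min; AcOH, −78 °C
Reagents that add atoms: lithium dimethylcuprate, [Li+].C[Cu-]C
Why: Gilman syn-carbocupration (conjugate addition) of the ynone; methyl and copper add to the same side, so the C3 chain and the C6 carbonyl end up cis (5Z). Cold protonation limits equilibration through the allenolate, which is the known weak point with ynones, so some E isomer is expected and is removed by chromatography.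

Step 9
Reactants: 16 (2S,3R,5Z,9Z)-1-chloro-2-hydroxy-10-iodo-6-methyl-3-(propan-2-yl)undeca-5,9-dien-4-one
Product: 18 (2Z,6Z,9R,10R)-9-hydroxy-3,7-dimethyl-10-(propan-2-yl)cyclodeca-2,6-dien-1-one, via diiodide 17 (not isolated)
Conditions: NaI (5 equiv), DMA, 60 °C; then syringe-pump addition to NiBr2·MeOCH2CH2OMe (30 mol%), 4,4′-di-tert-butyl-2,2′-bipyridine (30 mol%), Mn powder (4 equiv), DMA, 60 °C, final 2 mM
Reagents that add atoms: none
Why: Proposed new method: ring-closing version of the nickel-catalysed reductive cross-electrophile coupling of an alkenyl iodide with an alkyl iodide (closest known reaction: the intermolecular nickel/iodide-cocatalysed coupling of epoxides or iodohydrins with aryl and alkenyl halides, which runs through the same β-hydroxyalkyl radical). Zerovalent nickel inserts into the alkenyl C–I bond with retention of the Z geometry, halogen-atom abstraction from 17 gives the primary C9 radical, the alkenyl nickel (divalent) captures it, and reductive elimination forms C9–C10 and the ten-membered ring. No stereocentre is formed; C7 and C8 are carried through. The closure is done at the enone stage because there the C9 radical can only reach a polarity-mismatched enone α-carbon or a fully substituted β-carbon, whereas after step 10 it would be an ordinary hex-5-enyl radical.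

Step 10
Reactants: 18 (2Z,6Z,9R,10R)-9-hydroxy-3,7-dimethyl-10-(propan-2-yl)cyclodeca-2,6-dien-1-one; 7 4-[(tert-butyldimethylsilyl)oxy]-3-methoxybenzaldehyde
Product: 20 (1R,3Z,7Z,9R,10S)-9-hydroxy-3,7-dimethyl-10-(propan-2-yl)cyclodeca-3,7-dien-1-yl 4-hydroxy-3-methoxybenzoate, via silyl ether 19 (not isolated)
Conditions: SmI2 (30 mol%, premixed with 7), 7 (5 equiv), THF, −10 °C; then KHF2, MeOH, 23 °C
Reagents that add atoms: none
Why: Evans–Tishchenko reduction, then fluoride cleavage of the aryl silyl ether; the C8 alkoxide adds to 7 and the hemiacetal bound to trivalent samarium delivers hydride to C6 through a chair-like six-membered transition state, which gives the 1,3-anti alcohol (C6 R, hence trans to the isopropyl group) and leaves the aryl ester on C8.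

**Compound list**
1 | benzene-1,2-diol (catechol) | Oc1ccccc1O | starting material
2 | 2-methoxyphenol (guaiacol) | COc1ccccc1O | intermediate
3 | oxoacetic acid (glyoxylic acid) | O=CC(=O)O | starting material
4 | (RS)-hydroxy(4-hydroxy-3-methoxyphenyl)acetic acid | COc1cc(C(O)C(=O)O)ccc1O | intermediate
5 | (4-hydroxy-3-methoxyphenyl)(oxo)acetic acid | COc1cc(C(=O)C(=O)O)ccc1O | intermediate
6 | 4-hydroxy-3-methoxybenzaldehyde (vanillin) | COc1cc(C=O)ccc1O | intermediate
7 | 4-[(tert-butyldimethylsilyl)oxy]-3-methoxybenzaldehyde | COc1cc(C=O)ccc1O[Si](C)(C)C(C)(C)C | intermediate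
8 | pent-4-ynal | C#CCCC=O | starting material
9 | (5Z)-6-iodohept-5-en-1-yne | C#CCC/C=C(\I)C | intermediate
10 | 3-methylbutanal | CC(C)CC=O | starting material
11 | chloroacetaldehyde | ClCC=O | starting material
12 | (2R,3S)-4-chloro-3-hydroxy-2-(propan-2-yl)butanal | O=C[C@H](C(C)C)[C@H](O)CCl | intermediate
13 | [(5Z)-6-iodohept-5-en-1-yn-1-yl]magnesium bromide | Br[Mg]C#CCC/C=C(\I)C | intermediate
14 | (2S,3S,4RS,9Z)-1-chloro-10-iodo-3-(propan-2-yl)undec-9-en-5-yne-2,4-diol | ClC[C@@H](O)[C@@H](C(C)C)C(O)C#CCC/C=C(\I)C | intermediate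
15 | (2S,3R,9Z)-1-chloro-2-hydroxy-10-iodo-3-(propan-2-yl)undec-9-en-5-yn-4-one | ClC[C@@H](O)[C@@H](C(C)C)C(=O)C#CCC/C=C(\I)C | intermediate
16 | (2S,3R,5Z,9Z)-1-chloro-2-hydroxy-10-iodo-6-methyl-3-(propan-2-yl)undeca-5,9-dien-4-one | ClC[C@@H](O)[C@@H](C(C)C)C(=O)/C=C(C)\CC/C=C(\I)C | intermediate
17 | (2S,3R,5Z,9Z)-2-hydroxy-1,10-diiodo-6-methyl-3-(propan-2-yl)undeca-5,9-dien-4-one | IC[C@@H](O)[C@@H](C(C)C)C(=O)/C=C(C)\CC/C=C(\I)C | intermediate
18 | (2Z,6Z,9R,10R)-9-hydroxy-3,7-dimethyl-10-(propan-2-yl)cyclodeca-2,6-dien-1-one | O[C@@H]1C/C(C)=C\CC/C(C)=C\C(=O)[C@@H]1C(C)C | intermediate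
19 | (1R,3Z,7Z,9R,10S)-9-hydroxy-3,7-dimethyl-10-(propan-2-yl)cyclodeca-3,7-dien-1-yl 4-[(tert-butyldimethylsilyl)oxy]-3-methoxybenzoate | COc1cc(C(=O)O[C@@H]2C/C(C)=C\CC/C(C)=C\[C@@H](O)[C@@H]2C(C)C)ccc1O[Si](C)(C)C(C)(C)C | intermediate
20 | (1R,3Z,7Z,9R,10S)-9-hydroxy-3,7-dimethyl-10-(propan-2-yl)cyclodeca-3,7-dien-1-yl 4-hydroxy-3-methoxybenzoate | COc1cc(C(=O)O[C@@H]2C/C(C)=C\CC/C(C)=C\[C@@H](O)[C@@H]2C(C)C)ccc1O | target

**Step count**
Total steps: 10. Longest linear sequence: 6 steps (steps 5 to 10 from 10 and 11; equally steps 4 and 6 to 10 from 8).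

**Three steps most likely to fail**

Step 9 (radical ring closure). Likely problems are dimerisation, addition of the alkenylnickel or of the C9 radical to the enone, and retro-aldol of the β-hydroxy ketone. The fallback changes the order so that the ester is put on before the ring is closed. It sets out from 16: Evans–Tishchenko reduction with 7 (SmI2 30 mol%, THF, −10 °C) gives the open-chain hydroxy ester (2S,3S,4R,5Z,9Z)-1-chloro-4-hydroxy-10-iodo-6-methyl-3-(propan-2-yl)undeca-5,9-dien-2-yl 4-[(tert-butyldimethylsilyl)oxy]-3-methoxybenzoate F1. NaI in DMA turns it into the diiodide (2S,3S,4R,5Z,9Z)-4-hydroxy-1,10-diiodo-6-methyl-3-(propan-2-yl)undeca-5,9-dien-2-yl 4-[(tert-butyldimethylsilyl)oxy]-3-methoxybenzoate F2, and the nickel/manganese coupling then closes the ring to 19, where the route is rejoined (KHF2 as in step 10). This takes the enone and the aldol unit out of the radical step. The price is that the C9 radical of F2 is a hex-5-enyl radical towards C4=C5, so this variant is run with a full equivalent of the nickel complex to make capture faster than 5-exo cyclisation.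

Step 10 (Evans–Tishchenko on a ring ketone). The samarium chelate may not form across the ring, and a transannular oxa-Michael addition is possible. The fallback esterifies and reduces in separate operations. It sets out from 18 and 7: NaClO2, NaH2PO4 and 2-methylbut-2-ene oxidise 7 to 4-[(tert-butyldimethylsilyl)oxy]-3-methoxybenzoic acid F3. Yamaguchi esterification of the C8 hydroxyl of 18 (2,4,6-trichlorobenzoyl chloride, Et3N, DMAP, toluene, 0 °C) gives the keto ester (1R,3Z,7Z,10R)-3,7-dimethyl-9-oxo-10-(propan-2-yl)cyclodeca-3,7-dien-1-yl 4-[(tert-butyldimethylsilyl)oxy]-3-methoxybenzoate F4. 1,2-Reduction of the enone (NaBH4, CeCl3·7H2O, MeOH, −78 °C; if the ring gives the wrong C6 epimer, a CBS oxazaborolidine with catecholborane for catalyst control) gives 19, where the route is rejoined. The β-acyloxy ketone F4 can eliminate, so base is kept to a minimum.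

Step 6 (organomagnesium addition to an unprotected β-hydroxy aldehyde that can undergo retro-aldol cleavage or close to the epoxide). The fallback goes through the acid oxidation level. It sets out from 12: NaClO2, NaH2PO4 and 2-methylbut-2-ene in t-BuOH/H2O give (2R,3S)-4-chloro-3-hydroxy-2-(propan-2-yl)butanoic acid F5. EDC·HCl, MeNHOMe·HCl and N-methylmorpholine give the Weinreb amide (2R,3S)-4-chloro-3-hydroxy-N-methoxy-N-methyl-2-(propan-2-yl)butanamide F6. Reagent 13 (3 equiv, THF, −20 °C) adds once to the chelated amide and gives ynone 15 directly, where the route is rejoined; steps 6 and 7 are replaced.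

Further compounds
F1 | step 9 | (2S,3S,4R,5Z,9Z)-1-chloro-4-hydroxy-10-iodo-6-methyl-3-(propan-2-yl)undeca-5,9-dien-2-yl 4-[(tert-butyldimethylsilyl)oxy]-3-methoxybenzoate | COc1cc(C(=O)O[C@H](CCl)[C@@H](C(C)C)[C@H](O)/C=C(C)\CC/C=C(\I)C)ccc1O[Si](C)(C)C(C)(C)C
F2 | step 9 | (2S,3S,4R,5Z,9Z)-4-hydroxy-1,10-diiodo-6-methyl-3-(propan-2-yl)undeca-5,9-dien-2-yl 4-[(tert-butyldimethylsilyl)oxy]-3-methoxybenzoate | COc1cc(C(=O)O[C@H](CI)[C@@H](C(C)C)[C@H](O)/C=C(C)\CC/C=C(\I)C)ccc1O[Si](C)(C)C(C)(C)C
F3 | step 10 | 4-[(tert-butyldimethylsilyl)oxy]-3-methoxybenzoic acid | COc1cc(C(=O)O)ccc1O[Si](C)(C)C(C)(C)C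
F4 | step 10 | (1R,3Z,7Z,10R)-3,7-dimethyl-9-oxo-10-(propan-2-yl)cyclodeca-3,7-dien-1-yl 4-[(tert-butyldimethylsilyl)oxy]-3-methoxybenzoate | COc1cc(C(=O)O[C@@H]2C/C(C)=C\CC/C(C)=C\C(=O)[C@@H]2C(C)C)ccc1O[Si](C)(C)C(C)(C)C
F5 | step 6 | (2R,3S)-4-chloro-3-hydroxy-2-(propan-2-yl)butanoic acid | OC(=O)[C@H](C(C)C)[C@H](O)CCl
F6 | step 6 | (2R,3S)-4-chloro-3-hydroxy-N-methoxy-N-methyl-2-(propan-2-yl)butanamide | CON(C)C(=O)[C@H](C(C)C)[C@H](O)CCl
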